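The beta run ends, at its last reading, with 20.6% Sbt.Rea and 15.7% Int2. From that pair I reckon the share of Sbt.Rea in the new flasks, where Rea adds to Sbt, then to Sbt.Rea, then to Int2.

| flask | Sbt | Rea | remark | time |
|---|---|---|---|---|
| delta | 32 mM | 0.87 equiv | run made earlier |  |
| beta | 32 mM | 2.2 equiv | run made earlier |  |
| gamma | 32 mM | 4.3 equiv | run made earlier |  |
| eta | 37 mM | 1.8 equiv | run made earlier |  |
| east | 60 mM | 5.40 equiv |  | 1.0 h |
| south | 60 mM | 1.20 equiv |  | 1.0 h |
| north | 32 mM | 0.900 equiv |  | 1.0 h |
| west | 32 mM | 1.80 equiv |  | 1.0 h |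
| south-west | 20 mM | 1.20 equiv |  | 1.0 h |
| north-east | 100 mM | 1.80 equiv |  | 1.0 h |

| run | time / min | Sbt.Rea / % | Int2 / % |
|---|---|---|---|
| delta | 12.0 | 4.9 | 0.5 |
| delta | 25.0 | 8.5 | 0.9 |
| delta | 40.0 | 10.3 | 2.2 |
| delta | 50.0 | 11.5 | 2.3 |
| delta | 60.0 | 12.9 | 4.0 |
| beta | 12.0 | 10.2 | 0.9 |
| beta | 25.0 | 16.2 | 4.4 |
| beta | 40.0 | 19.2 | 8.9 |
| beta | 50.0 | 19.4 | 11.9 |
| beta | 60.0 | 20.6 | 15.7 |
| gamma | 5.00 | 9.8 | 1.8 |
| gamma | 10.0 | 14.2 | 3.7 |
| gamma | 15.0 | 19.0 | 6.7 |
| gamma | 30.0 | 21.2 | 16.8 |
| gamma | 60.0 | 17.4 | 29.9 |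
| eta | 12.0 | 10.6 | 1.7 |
| eta | 25.0 | 15.8 | 4.5 |
| eta | 40.0 | 17.9 | 7.5 |
| eta | 50.0 | 20.0 | 10.0 |
| eta | 60.0 | 20.3 | 12.7 |

(readings scatter by 0.5 percentage points)

- the earlier runs were read with a standard deviation of 0.5 percentage points
- on the list of suspects stand: Sbt + Rea -> Sbt.Rea; Rea + Sbt.Rea -> Int2; Rea + Int2 <-> Rea.Int2; Sbt <-> Int; Rea -> Sdp

- the flasks put in order of share of Sbt.Rea in all that became Sbt.Rea or Int2 or Rea.Int2, best first, at 1.0 h (east / south / north / west / south-west / north-east)
- the same order at 8.0 h (east / south / north / west / south-west / north-east)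
- the share of Sbt.Rea in all that became Sbt.Rea or Int2 or Rea.Int2 of the flask you put first, at 1.0 h
- the share of Sbt.Rea in all that became Sbt.Rea or Int2 or Rea.Int2 of the flask you put last, at 1.0 h

As my clock I take the exposure X, which is c(Rea) as charged times time, and I treat each addition as pseudo-first-order at that c(Rea). At small X, Sbt.Rea grows with X and Int2 with its square, so the share falls in a straight line. At large X, Sbt.Rea decays exponentially. The curve s = exp(−X/Xc) joins both ends, and it is exact when the second rate constant is 2 times the first. Rea.Int2 comes from Int2, so I count it on the Int2 side. Since X/Xc = ln(1 + c(Int2)/c(Sbt.Rea)), the beta pair gives 124 mM·h as the characteristic exposure Xc, the X that lowers the share by the factor e. The last readings of delta and gamma give 103 mM·h and 138 mM·h, and that spread is what I carry.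

At 1.0 h, X is 24.0 mM·h in south-west, 28.8 mM·h in north, 57.6 mM·h in west, 72.0 mM·h in south, 180 mM·h in north-east and 324 mM·h in east, and that is my order. South-west stands at 82.4% and east at 7.37%.

The weak link is c(Rea) held at its charge, although each addition consumes Rea on the way to 8.0 h. On the curve, the Rea used per Sbt is 2 − 3s + s·s. Setting this equal to the equivalents charged gives an end share of 42.8% for north, 29.6% for south and south-west, and 6.82% for west and north-east. East charges more Rea than the two additions take, so this balance gives it no end share, and I put it last. Within each tied pair I put the more dilute flask ahead, which gives north, south-west, south, west, north-east, east.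

The forecast says south-west > north > west > south > north-east > east at 1.0 h, on the ground that “the share therefore follows absolute [Rea]”; for 8.0 h it turns to the equivalents charged and says north > south-west > south > west > north-east > east. Its top is 83% and its low 13%. Its orders are mine, but my low of 7.37% lies under its figure.

The simulation gives south-west > north > west > south > north-east > east and north > south-west > south > west > north-east > east, with top 80.3% and low 8.66%.

    Sbt + Rea → Sbt.Rea (k = 0.00270 /M/s)
    Rea + Sbt.Rea → Int2 (k = 0.00521 /M/s)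
    Rea + Int2 ⇌ Rea.Int2 (K = 19.0 /M, k = 0.00164 /M/s)
    Sbt ⇌ Int (K = 0.720, k = 1.81 × 10⁻⁴ /s)
    Rea → Sdp (k = 4.61 × 10⁻⁷ /s)

Here k2 is 1.93 times k1. The neighbouring flask is east with 36 mM of Sbt, so its X is 194 mM·h and the curve gives 20.9%. The flask gives 19.7%, with 37.2% Int2 and 18.1% Rea.Int2.

The earlier runs and the new flask are calculated for an exercise; scatter was added.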